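**Retrosynthetic overview**

- The target is one unstrained 27-membered ring (26 carbons and the ring oxygen) with a single lactone and no stereocentre. Carbons are numbered C1 (lactone C=O) to C26 (OCH2).
- Last disconnection: C2–C3 and C14–C15 are taken back to alkenes, so the target comes from a 27-membered 2,14-dienolide by hydrogenation.
- Key disconnection: both alkenes are cut at once by ring-expansion metathesis. The feature that allows this is that the ring divides into C1–C2 with the ester (an acrylate), C3–C14 (the twelve ring carbons of cyclododecene) and C15–C26 with the ring oxygen (a tridec-12-en-1-yl chain).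
- The acrylate diene comes from tridec-12-en-1-ol and acryloyl chloride. The alcohol comes from the Grignard reagent of 11-bromoundec-1-ene and oxirane.
- Ring order: there is only one ring, the 27-membered macrolactone, and it is closed in the key step.

Key step: step 3

Assumption: commercial cyclododecene is a cis/trans mixture; both isomers ring-open to the same chain, so the mixture can be used, and 8 is drawn as the Z isomer.

**Route**

Step 1
Reactants: 1 11-bromoundec-1-ene; 2 oxirane
Product: 5 tridec-12-en-1-ol, via undec-10-enylmagnesium bromide 3 (not isolated), via bromomagnesium tridec-12-en-1-olate 4 (not isolated)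
Conditions: Mg, THF, 40 °C; CuI (10 mol%), oxirane (1.5 equiv, THF solution), −30 → 0 °C; then 1 M HCl, 0 °C
Reagents that add atoms: oxirane, C1CO1
Why: Magnesium insertion into the primary C–Br bond gives Grignard reagent 3, which under CuI catalysis opens oxirane by SN2 attack at carbon (Grignard epoxide opening, a two-carbon homologation) to alkoxide 4, protonated on work-up; the remote terminal alkene is inert and no stereocentre arises.

Step 2
Reactants: 5 tridec-12-en-1-ol; 6 acryloyl chloride
Product: 7 tridec-12-en-1-yl prop-2-enoate (tridec-12-en-1-yl acrylate)
Conditions: acryloyl chloride (1.2 equiv), Et3N (1.5 equiv), BHT (cat.), CH2Cl2, 0 °C → rt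
Reagents that add atoms: acryloyl chloride, C=CC(=O)Cl
Why: O-Acylation of a primary alcohol by an acid chloride with an amine base is fast at 0 °C and leaves the isolated alkene untouched, and the trace of BHT should suppress radical polymerisation of the acrylate.

Step 3
Reactants: 7 tridec-12-en-1-yl prop-2-enoate; 8 (Z)-cyclododecene
Product: 9 (3E,15E)-1-oxacycloheptacosa-3,15-dien-2-one
Conditions: 8 (1.5 equiv), second-generation Grubbs catalyst (H2IMes)(PCy3)Cl2Ru=CHPh (5 mol%, two portions), 1,4-benzoquinone (10 mol%), CH2Cl2 (5 mM in 7), 40 °C, Ar sweep; ethyl vinyl ether quench
Reagents that add atoms: (Z)-cyclododecene, C1CCCC/C=C\CCCCC1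
Why: The benzylidene is exchanged first at the unhindered, electron-rich C12=C13 vinyl group of 7; the alkyl alkylidene so formed adds to cyclododecene 8 by [2+2] cycloaddition and cycloreversion, which moves the carbene twelve carbons down the chain, and this carbene closes onto the acrylate CH=CH2 with loss of ethene. The closest known reaction is ring-expansion metathesis, in which the same catalyst inserts cycloalkenes into acrylate-terminated acyclic dienes, together with macrocyclic ring-closing metathesis onto acrylates. The 27-membered ring closes end to end, the C2=C3 bond (target numbering) being the ring-closing event and the C14=C15 bond arising from the preceding ring-opening cross-metathesis. No stereocentre is formed; E geometry is expected at the enoate and an E-rich mixture at C14=C15, and both alkenes are removed in step 4. The selectivity needed is uptake of exactly one molecule of 8: the electron-poor acrylate is the slowest partner, so chain extension at the alkyl alkylidene can run ahead of closure, rings and oligomers that carry extra cyclododecene units are joined through unconjugated alkenes and can shed 8 again at 5 mM, whereas the conjugated enoate, once formed, should re-enter metathesis only slowly. The leak is closure before insertion to the 15-membered enoate lactone, countered by the excess of 8, and 1,4-benzoquinone is added to stop Ru–H alkene migration that would shorten the chain.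

Step 4
Reactants: 9 (3E,15E)-1-oxacycloheptacosa-3,15-dien-2-one
Product: 10 26-hexacosanolide (oxacycloheptacosan-2-one)
Conditions: H2 (1 atm), 10% Pd/C, EtOAc, rt
Reagents that add atoms: none
Why: Heterogeneous catalytic hydrogenation over Pd/C should saturate both the conjugated C2=C3 and the isolated C14=C15 alkene whatever their geometry while the lactone is inert, and since no stereocentre is created all alkene isomers converge on one product.

**Compound list**

1 | 11-bromoundec-1-ene | C=CCCCCCCCCCBr | starting material
2 | oxirane | C1CO1 | starting material
3 | undec-10-enylmagnesium bromide | C=CCCCCCCCCC[Mg]Br | intermediate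
4 | bromomagnesium tridec-12-en-1-olate | C=CCCCCCCCCCCCO[Mg]Br | intermediate
5 | tridec-12-en-1-ol | C=CCCCCCCCCCCCO | intermediate
6 | acryloyl chloride | C=CC(=O)Cl | starting material
7 | tridec-12-en-1-yl prop-2-enoate | C=CC(=O)OCCCCCCCCCCCC=C | intermediate
8 | (Z)-cyclododecene | C1CCCC/C=C\CCCCC1 | starting material
9 | (3E,15E)-1-oxacycloheptacosa-3,15-dien-2-one | O=C1/C=C/CCCCCCCCCC/C=C/CCCCCCCCCCCO1 | intermediate
10 | 26-hexacosanolide (oxacycloheptacosan-2-one) | O=C1CCCCCCCCCCCCCCCCCCCCCCCCCO1 | target

**Step count and risks**

Total step count: 4. Longest linear sequence: 4 steps (1 → 5 → 7 → 9 → 10).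

Steps most likely to fail:

1. Step 3 (key step). Several processes can go wrong:
   - The alkylidene at the alkyl end may close onto the acrylate before any cyclododecene is taken up, which gives a 15-membered ring.
   - More than one cycloalkene unit may be inserted before closure.
   - Intermolecular enoate-forming cross-metathesis may build linear oligomers that no longer equilibrate.
   - Alkene migration followed by metathesis may remove CH2 units.

   Fallback: the ring size is fixed by an ester instead of by the number of inserted cycloalkene units. The fallback sets out from bromide 1 through its Grignard reagent 3 and comes back at target 10. Grignard reagent 3 would open oxetane (CuI cat., THF, 0 °C → rt, then 1 M HCl) to give tetradec-13-en-1-ol F1. Half of this alcohol would be oxidised (CrO3, aqueous H2SO4, acetone, 0 °C, Jones oxidation) to tetradec-13-enoic acid F2. Steglich esterification of the acid with the remaining alcohol (DCC, DMAP, CH2Cl2) should give tetradec-13-en-1-yl tetradec-13-enoate F3. Its two unactivated terminal alkenes should undergo ordinary macrocyclic ring-closing metathesis ((H2IMes)(PCy3)Cl2Ru=CHPh, CH2Cl2, 2 mM, 40 °C) to (E)-1-oxacycloheptacos-14-en-2-one F4; an E/Z mixture is expected and the E isomer is drawn. Hydrogenation under the conditions of step 4 would then give 10.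

2. Step 1. Homocoupling of the bromide may occur during Grignard formation, bromide may open oxirane in competition (halohydrin formation), and loss of the volatile epoxide may leave the Grignard reagent unconsumed.

   Fallback: the two carbons are added by enolate alkylation and reduction. The fallback sets out from 1 and comes back at 5. tert-Butyl acetate would be deprotonated with LiN(iPr)2 (THF, −78 °C) and alkylated with 1 (DMPU, −78 °C → rt) to give tert-butyl tridec-12-enoate F5. Reduction with LiAlH4 (THF, 0 °C) should give alcohol 5.

3. Step 2. Radical polymerisation of the acrylate may occur during the acylation or on concentration, and chloride or amine may add in conjugate fashion to the new enoate.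

   Fallback: the acrylate is carried in masked form. The fallback sets out from 5 and comes back at 7. Acylation of 5 with 3-chloropropanoyl chloride (pyridine, CH2Cl2, 0 °C) should give the storable tridec-12-en-1-yl 3-chloropropanoate F6. Elimination of HCl with Et3N (CH2Cl2, 40 °C, E1cB) just before the metathesis would release acrylate 7.

**Further compounds**

F1 | step 3 | tetradec-13-en-1-ol | C=CCCCCCCCCCCCCO
F2 | step 3 | tetradec-13-enoic acid | C=CCCCCCCCCCCCC(=O)O
F3 | step 3 | tetradec-13-en-1-yl tetradec-13-enoate | C=CCCCCCCCCCCCC(=O)OCCCCCCCCCCCCC=C
F4 | step 3 | (E)-1-oxacycloheptacos-14-en-2-one | O=C1CCCCCCCCCCC/C=C/CCCCCCCCCCCCO1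
F5 | step 1 | tert-butyl tridec-12-enoate | C=CCCCCCCCCCCC(=O)OC(C)(C)C
F6 | step 2 | tridec-12-en-1-yl 3-chloropropanoate | ClCCC(=O)OCCCCCCCCCCCC=C
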